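**Retrosynthetic overview**

1. The C2 hydroxyl is added last by allylic oxidation of the 1-methylidene group. The C9 chloride comes from a C9 carbinol (methyl addition to a C9 ketone, then retentive chlorination), and the equatorial C8 bromide from regiospecific α-bromination of that ketone.
2. The C9 ketone is traced, by a reductive carbonyl transposition that deletes a C7 oxygen, to a spiro 1,7,9-trione. Ring B of this trione is cut at C6–C11 and C8–C9, giving a ring A β-diketone (2-acetyl-4-bromo-3,3-dimethylcyclohexanone) and methyl acrylate, joined in one Michael–Claisen [3+3] spiroannulation.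
3. Enabling feature: in ring B the spiro carbon C6 lies between C1 of ring A (the methylidene carbon, a ketone until step 7) and C7, and the C(CH3)Cl carbon C9 stands 1,3 to C7. With oxygen on C7 and C9, C6 is the central carbon of a 1,3-diketone (soft Michael donor) and C8/C9 are the α-carbon and acyl carbon of a Claisen closure.
4. Ring A, with its C4 bromide and C5 gem-dimethyl group, is made by bromonium-ion cyclisation of an enantioenriched vicinal bromochloride (from prenol) onto the central carbon of an acetylacetone unit.
5. Order of ring formation: ring A (step 4), then ring B (step 5).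

Key step: step 5

Remark: positions in spirocycles 11–22 (and in the Why lines) carry the locants of the target: C1 bears the methylidene, C2 is the carbinol carbon, C4 the CHBr of ring A, C5 the CMe2 carbon, C6 the spiro carbon, C7 the CH2 next to C8, C8 the CHBr of ring B, C9 the C(CH3)Cl carbon, C10–C11 the CH2–CH2 arm.

**Route**

Step 1
Reactants: 1 3-methylbut-2-en-1-ol (prenol)
Product: 2 (2R)-2-bromo-3-chloro-3-methylbutan-1-ol
Conditions: NBS, ClTi(OiPr)3, enantiopure tridentate Schiff-base ligand (20 mol %), hexanes, −20 °C
Reagents that add atoms: N-bromosuccinimide, O=C1CCC(=O)N1Br; chlorotitanium triisopropoxide, CC(C)O[Ti](Cl)(OC(C)C)OC(C)C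
Why: Catalytic enantioselective bromochlorination of an allylic alcohol, in which the titanium alkoxide of 1 takes up Br+ and chloride in an anti, Markovnikov sense (Br at C2, Cl at the tertiary carbon) and the ligand enantiomer is chosen to give the 2R centre, which becomes C4 of the target.

Step 2
Reactants: 2 (2R)-2-bromo-3-chloro-3-methylbutan-1-ol
Product: 3 (2R)-2-bromo-3-chloro-3-methylbutyl trifluoromethanesulfonate
Conditions: Tf2O, 2,6-lutidine, CH2Cl2, −78 °C; used at once
Reagents that add atoms: trifluoromethanesulfonic anhydride, O=S(=O)(OS(=O)(=O)C(F)(F)F)C(F)(F)F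
Why: O-Sulfonylation of a primary alcohol at low temperature should give the triflate without touching the CHBr stereocentre.

Step 3
Reactants: 3 (2R)-2-bromo-3-chloro-3-methylbutyl trifluoromethanesulfonate, 4 pentane-2,4-dione (acetylacetone)
Product: 6 (7R)-7-bromo-8-chloro-8-methylnonane-2,4-dione, via pentane-2,4-dione dianion 5 (not isolated)
Conditions: LiN(i-Pr)2 (2.1 equiv), THF, −78 → 0 °C; then 3, −78 °C; aq. HCl
Reagents that add atoms: none
Why: Dianion γ-alkylation of a 1,3-diketone, in which the terminal carbanion is the most nucleophilic site and should displace the primary triflate by SN2 at −78 °C faster than it induces elimination, leaving the CHBr centre unchanged.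

Step 4
Reactants: 6 (7R)-7-bromo-8-chloro-8-methylnonane-2,4-dione
Product: 8 (4R)-2-acetyl-4-bromo-3,3-dimethylcyclohexan-1-one (enol/keto tautomers and C2 epimers), via bromonium ion 7 (not isolated)
Conditions: (CF3)2CHOH, 23 °C
Reagents that add atoms: none
Why: Solvolytic ionisation of the tertiary chloride is assisted by the neighbouring bromine, and the resulting enantiopure bromonium ion should be opened at its tertiary carbon by the central carbon of the diketone enol in a chair-like 6-endo cation–enol cyclisation (C-alkylation being the thermodynamic outcome, since an O-alkylated enol ether would re-ionise in the HCl that forms), which builds ring A with the CHBr configuration retained.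

Step 5
Reactants: 8 (4R)-2-acetyl-4-bromo-3,3-dimethylcyclohexan-1-one, 9 methyl acrylate
Product: 11 (4R,6R)-4-bromo-5,5-dimethylspiro[5.5]undecane-1,7,9-trione (7,9-dione enolised), via Michael adduct 10 (not isolated)
Conditions: KOtBu (0.1 equiv), THF, 0 → 23 °C; then KOtBu (2.5 equiv), THF, 0 → 40 °C; aq. HCl
Reagents that add atoms: none
Why: The potassium enolate of β-diketone 8 adds through its central carbon C6 to methyl acrylate (Michael addition, new C6–C11 bond) to give 10, and with excess KOtBu the acetyl methyl enolate (C8) then acylates itself with the ester carbon C9 (Claisen condensation, new C8–C9 bond, loss of methoxide), the product being held as the stabilised 1,3-dione enolate. The closest known reaction type is the consecutive Michael–Claisen synthesis of cyclohexane-1,3-diones from methyl ketones and acrylates. Ring B is closed by a 6-(enolendo)-exo-trig acyl substitution. The one new stereocentre, the quaternary spiro carbon C6, is set in the Michael step: the planar enolate should take up the acrylate on the face anti to the pseudo-axial C5 methyl group, which lies on the side of the equatorial C4 bromine, so that C11 enters trans to bromine, and the enol tautomers and C6 epimers of 8 converge on this one configuration. The step needs C-alkylation at the hindered C6 and closure from C8 only; the first is favoured by the soft, doubly stabilised enolate and the unhindered acceptor, the second by thermodynamic funnelling, because only closure from C8 gives a 1,3-dione that can be deprotonated, whereas closure from C2 would give a bridged, non-enolisable dione that reverts. The hindered alkoxide should keep retro-Claisen cleavage of the 2,2-disubstituted 1,3-diketone low.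

Step 6
Reactants: 11 (4R,6R)-4-bromo-5,5-dimethylspiro[5.5]undecane-1,7,9-trione
Product: 12 (4R,6R)-4-bromo-9-methoxy-5,5-dimethylspiro[5.5]undec-8-ene-1,7-dione
Conditions: MeOH, cat. TsOH, 4 Å MS, CH2Cl2, 40 °C
Reagents that add atoms: methanol, CO
Why: Acid-catalysed enol etherification of a cyclic 1,3-dione under equilibrating conditions should place the methoxy group on the less hindered carbonyl carbon C9, leaving the vinylogous-ester carbonyl at C7 next to the spiro centre, while the hindered C1 ketone does not ketalise.

Step 7
Reactants: 12 (4R,6R)-4-bromo-9-methoxy-5,5-dimethylspiro[5.5]undec-8-ene-1,7-dione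
Product: 13 (4R,6S)-4-bromo-9-methoxy-5,5-dimethyl-1-methylidenespiro[5.5]undec-8-en-7-one
Conditions: Cp2Ti(μ-Cl)(μ-CH2)AlMe2, pyridine, THF, −40 → 0 °C
Reagents that add atoms: titanium–aluminium methylidene reagent Cp2Ti(Cl)CH2AlMe2, C[Al](C)C[Ti](Cl)(C1C=CC=C1)C1C=CC=C1
Why: Carbonyl methylenation by a titanium methylidene is non-basic and tolerates hindered, enolisable ketones, and the saturated C1 ketone should react much faster than the vinylogous-ester carbonyl.

Step 8
Reactants: 13 (4R,6S)-4-bromo-9-methoxy-5,5-dimethyl-1-methylidenespiro[5.5]undec-8-en-7-one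
Product: 15 (4R,6S)-4-bromo-5,5-dimethyl-1-methylidenespiro[5.5]undec-7-en-9-one, via allylic alcohol 14 (not isolated)
Conditions: i-Bu2AlH, toluene, −78 °C; then 1 M HCl, THF, 23 °C
Reagents that add atoms: none
Why: Stork–Danheiser transposition, in which 1,2-reduction of the vinylogous-ester carbonyl followed by acid hydrolysis of the enol ether and β-elimination of water removes the C7 oxygen and leaves the C9 ketone as a 4,4-disubstituted cyclohexenone.

Step 9
Reactants: 15 (4R,6S)-4-bromo-5,5-dimethyl-1-methylidenespiro[5.5]undec-7-en-9-one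
Product: 18 (4R,6S,8S)-4,8-dibromo-5,5-dimethyl-1-methylidenespiro[5.5]undecan-9-one, via silyl enol ether 16 (not isolated), via axial bromo ketone 17 (not isolated)
Conditions: LiBH(s-Bu)3, THF, −78 °C; Me3SiCl, Et3N, −78 → 0 °C; NBS, THF, −78 °C; then LiBr (cat.), acetone, 23 °C
Reagents that add atoms: N-bromosuccinimide, O=C1CCC(=O)N1Br
Why: Conjugate hydride reduction of the enone gives the C8–C9 enolate regiospecifically, which is trapped as silyl enol ether 16 and brominated at C8, and bromide-mediated SN2 epimerisation should then funnel any axial epimer 17 into the equatorial bromide 18, because an axial C8 bromine clashes 1,3-diaxially with C1 of ring A, the axial substituent of the spiro carbon on ring B (the C5 quaternary carbon is held equatorial).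

Step 10
Reactants: 18 (4R,6S,8S)-4,8-dibromo-5,5-dimethyl-1-methylidenespiro[5.5]undecan-9-one
Product: 19 (4R,6S,8S,9S)-4,8-dibromo-5,5,9-trimethyl-1-methylidenespiro[5.5]undecan-9-ol
Conditions: AlMe3 (3 equiv), toluene, −78 → 0 °C; then 1 M HCl
Reagents that add atoms: trimethylaluminium, C[Al](C)C
Why: 1,2-Addition of excess AlMe3 to a cyclohexanone should proceed by axial methyl delivery, on the ring B face opposite to the axial C1 group, giving the carbinol with axial methyl and equatorial hydroxyl trans to the equatorial C8 bromide, while the alkene and the alkyl bromides are inert.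

Step 11
Reactants: 19 (4R,6S,8S,9S)-4,8-dibromo-5,5,9-trimethyl-1-methylidenespiro[5.5]undecan-9-ol
Product: 21 (4R,6S,8S,9S)-4,8-dibromo-9-chloro-5,5,9-trimethyl-1-methylidenespiro[5.5]undecane, via chlorosulfite 20 (not isolated)
Conditions: SOCl2, Et2O, −20 → 0 °C (no amine base)
Reagents that add atoms: thionyl chloride, O=S(Cl)Cl
Why: Conversion of a tertiary alcohol into the chloride through its chlorosulfite (SNi-type ion-pair collapse), with the neighbouring C8 bromine bridging the developing cation on its own face, should deliver chloride with retention and anti to bromine, giving the trans-diequatorial bromochloride.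

Step 12
Reactants: 21 (4R,6S,8S,9S)-4,8-dibromo-9-chloro-5,5,9-trimethyl-1-methylidenespiro[5.5]undecane
Product: 22 (2R,4R,6S,8S,9S)-4,8-dibromo-9-chloro-5,5,9-trimethyl-1-methylidenespiro[5.5]undecan-2-ol (CNP0150021.1)
Conditions: SeO2 (0.3 equiv), t-BuOOH, CH2Cl2, 23 °C
Reagents that add atoms: tert-butyl hydroperoxide, CC(C)(C)OO (terminal oxidant); selenium dioxide, O=[Se]=O (oxygen relay)
Why: Selenium dioxide allylic hydroxylation (ene reaction, then [2,3]-sigmatropic shift) of the 1,1-disubstituted alkene can occur only at the allylic C2 methylene and returns the exocyclic double bond, and abstraction of the axial C2–H with axial C–O formation should give the axial alcohol, trans to the equatorial C4 bromide.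

**Compound list**

1 | 3-methylbut-2-en-1-ol (prenol) | CC(C)=CCO | starting material
2 | (2R)-2-bromo-3-chloro-3-methylbutan-1-ol | OC[C@@H](Br)C(C)(C)Cl | intermediate
3 | (2R)-2-bromo-3-chloro-3-methylbutyl trifluoromethanesulfonate | O=S(=O)(OC[C@@H](Br)C(C)(C)Cl)C(F)(F)F | intermediate
4 | pentane-2,4-dione (acetylacetone) | CC(=O)CC(C)=O | starting material
5 | pentane-2,4-dione dianion, dilithium salt | [Li+].[Li+].[CH2-]C(=O)[CH-]C(C)=O | intermediate
6 | (7R)-7-bromo-8-chloro-8-methylnonane-2,4-dione | CC(=O)CC(=O)CC[C@@H](Br)C(C)(C)Cl | intermediate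
7 | bromonium (bromiranium) ion from 6, chloride salt | CC(=O)CC(=O)CC[C@H]1[Br+]C1(C)C.[Cl-] | intermediate
8 | (4R)-2-acetyl-4-bromo-3,3-dimethylcyclohexan-1-one | CC(=O)C1C(=O)CC[C@@H](Br)C1(C)C | intermediate
9 | methyl acrylate | C=CC(=O)OC | starting material
10 | methyl 3-[(1S,3R)-1-acetyl-3-bromo-2,2-dimethyl-6-oxocyclohexyl]propanoate | COC(=O)CC[C@]1(C(C)=O)C(=O)CC[C@@H](Br)C1(C)C | intermediate
11 | (4R,6R)-4-bromo-5,5-dimethylspiro[5.5]undecane-1,7,9-trione | O=C1CC[C@@H](Br)C(C)(C)[C@]12CCC(=O)CC2=O | intermediate
12 | (4R,6R)-4-bromo-9-methoxy-5,5-dimethylspiro[5.5]undec-8-ene-1,7-dione | COC1=CC(=O)[C@@]2(CC1)C(=O)CC[C@@H](Br)C2(C)C | intermediate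
13 | (4R,6S)-4-bromo-9-methoxy-5,5-dimethyl-1-methylidenespiro[5.5]undec-8-en-7-one | COC1=CC(=O)[C@@]2(CC1)C(=C)CC[C@@H](Br)C2(C)C | intermediate
14 | (4R,6S)-4-bromo-9-methoxy-5,5-dimethyl-1-methylidenespiro[5.5]undec-8-en-7-ol (C7 epimers) | COC1=CC(O)[C@@]2(CC1)C(=C)CC[C@@H](Br)C2(C)C | intermediate
15 | (4R,6S)-4-bromo-5,5-dimethyl-1-methylidenespiro[5.5]undec-7-en-9-one | O=C1C=C[C@@]2(CC1)C(=C)CC[C@@H](Br)C2(C)C | intermediate
16 | [(4R,6S)-4-bromo-5,5-dimethyl-1-methylidenespiro[5.5]undec-8-en-9-yl]oxy(trimethyl)silane | C=C1CC[C@@H](Br)C(C)(C)[C@]12CCC(O[Si](C)(C)C)=CC2 | intermediate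
17 | (4R,6S,8R)-4,8-dibromo-5,5-dimethyl-1-methylidenespiro[5.5]undecan-9-one (axial C8 bromide) | C=C1CC[C@@H](Br)C(C)(C)[C@]12CCC(=O)[C@H](Br)C2 | intermediate
18 | (4R,6S,8S)-4,8-dibromo-5,5-dimethyl-1-methylidenespiro[5.5]undecan-9-one (equatorial C8 bromide) | C=C1CC[C@@H](Br)C(C)(C)[C@]12CCC(=O)[C@@H](Br)C2 | intermediate
19 | (4R,6S,8S,9S)-4,8-dibromo-5,5,9-trimethyl-1-methylidenespiro[5.5]undecan-9-ol | C=C1CC[C@@H](Br)C(C)(C)[C@]12CC[C@](C)(O)[C@@H](Br)C2 | intermediate
20 | chlorosulfite of 19 | C=C1CC[C@@H](Br)C(C)(C)[C@]12CC[C@](C)(OS(Cl)=O)[C@@H](Br)C2 | intermediate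
21 | (4R,6S,8S,9S)-4,8-dibromo-9-chloro-5,5,9-trimethyl-1-methylidenespiro[5.5]undecane | C=C1CC[C@@H](Br)C(C)(C)[C@]12CC[C@](C)(Cl)[C@@H](Br)C2 | intermediate
22 | (2R,4R,6S,8S,9S)-4,8-dibromo-9-chloro-5,5,9-trimethyl-1-methylidenespiro[5.5]undecan-2-ol | C=C1[C@H](O)C[C@@H](Br)C(C)(C)[C@]12CC[C@](C)(Cl)[C@@H](Br)C2 | target

**Summary**

Total step count: 12. Longest linear sequence: 12 steps (1 to 22); 4 and 9 enter as purchased fragments.

Steps most likely to fail:

Step 5. The Michael addition at a carbon next to the quaternary C5 may be slow or reverse, alkoxide may cleave the diketone (retro-Claisen), or facial selectivity may be poor. The fallback sets out from 8 and comes back at 10, which is then cyclised with KOtBu to 11 as in step 5. O-Allylation of 8 (allyl bromide, K2CO3, acetone) should give allyl enol ether F1. Heating (toluene, 110 °C) should bring about a Claisen rearrangement, which tolerates vicinal quaternary carbons and should place the allyl group on the face anti to the pseudo-axial methyl, giving C-allyl diketone F2. Hydroboration–oxidation (9-BBN; NaBO3) should give primary alcohol F3, oxidation (TEMPO, PhI(OAc)2; then NaClO2) carboxylic acid F4, and esterification (Me3SiCHN2, MeOH) 10.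

Step 4. Ring closure through the enol oxygen in place of carbon, or loss of HCl to an alkene, may compete with C-cyclisation. The fallback sets out from 6 and comes back at 8. Silylation (Me3SiCl, Et3N) should give trimethylsilyl enol ether F5, in which oxygen is blocked. A Lewis acid (ZnCl2 or TiCl4, CH2Cl2, −78 °C) should then ionise the tertiary chloride with bromine participation, and the silyl enol ether carbon should capture the bromonium ion (intramolecular α-tert-alkylation of a silyl enol ether), giving 8 after loss of the silyl group.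

Step 11. An open tertiary cation may be captured on the wrong face, or may eliminate, so that the C9 configuration is lost. The fallback sets out from 15 and comes back at 21. Conjugate reduction with enolate triflation (LiBH(s-Bu)3, THF, −78 °C; then PhNTf2) should give enol triflate F6, and methyl coupling (Me2CuLi, THF, −20 °C) diene F7. Bromochlorination of the more electron-rich trisubstituted ring B alkene (NBS, ClTi(OiPr)3, CH2Cl2, −20 °C) should then proceed by anti addition, with Br+ taken up on the face remote from the axial C1 group and chloride opening the tertiary terminus, to give 21.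

**Further compounds**

F1 | step 5 | 1-[(5R)-5-bromo-6,6-dimethyl-2-(prop-2-enyloxy)cyclohex-1-en-1-yl]ethan-1-one | CC(=O)C1=C(OCC=C)CC[C@@H](Br)C1(C)C
F2 | step 5 | (2S,4R)-2-acetyl-4-bromo-3,3-dimethyl-2-(prop-2-enyl)cyclohexan-1-one | C=CC[C@]1(C(C)=O)C(=O)CC[C@@H](Br)C1(C)C
F3 | step 5 | (2S,4R)-2-acetyl-4-bromo-2-(3-hydroxypropyl)-3,3-dimethylcyclohexan-1-one | OCCC[C@]1(C(C)=O)C(=O)CC[C@@H](Br)C1(C)C
F4 | step 5 | 3-[(1S,3R)-1-acetyl-3-bromo-2,2-dimethyl-6-oxocyclohexyl]propanoic acid | OC(=O)CC[C@]1(C(C)=O)C(=O)CC[C@@H](Br)C1(C)C
F5 | step 4 | (7R)-7-bromo-8-chloro-8-methyl-4-(trimethylsilyloxy)non-3-en-2-one | CC(=O)C=C(O[Si](C)(C)C)CC[C@@H](Br)C(C)(C)Cl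
F6 | step 11 | (4R,6S)-4-bromo-5,5-dimethyl-1-methylidenespiro[5.5]undec-8-en-9-yl trifluoromethanesulfonate | C=C1CC[C@@H](Br)C(C)(C)[C@]12CCC(OS(=O)(=O)C(F)(F)F)=CC2
F7 | step 11 | (4R,6S)-4-bromo-5,5,9-trimethyl-1-methylidenespiro[5.5]undec-8-ene | C=C1CC[C@@H](Br)C(C)(C)[C@]12CCC(C)=CC2
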